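Cuts, in retrosynthetic order (chain carbons counted from the ester oxygen): the two phenols are masked as benzyl ethers and C12–C13 is taken back to an alkene. C12=C13 is cut first, then the acyl–O bond of the ester, then C10–C11.
Enabling feature: C13–C18 with the methyl branch on C16 is C6–C1 of (R)-β-citronellene 1 once its vinyl group (C17–C18) is saturated. The terpene's isopropylidene carbon sits on C13, where metathesis can exchange it for C12. The only ring, the catechol arene, is bought, and no ring is formed.
Forward: an allyl unit (C11, C12 and a sacrificial CH2) is joined to a C1–C10 bromo alcohol, and the alcohol is acylated with the dibenzylated acid. The terpene end is then attached at C12=C13, and one hydrogenation saturates the chain and frees the catechol.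
Stereochemistry: C16 (S) is C3 of 1, and no step makes or breaks a bond at this carbon.

Key step: step 6

Assumption: the purchased (R)-β-citronellene is taken as enantiomerically pure; because C16 is never touched, the enantiomeric purity of the target equals that of this lot, which should be assayed by chiral GC before use.

Step 1
Reactants: 1 (R)-3,7-dimethylocta-1,6-diene ((R)-β-citronellene)
Product: 2 (S)-2,6-dimethyloct-2-ene
Conditions: 2-nitrobenzenesulfonohydrazide (NBSH, 2.5 equiv, in portions), Et3N, CH2Cl2, rt; pentane/silica plug, distillation
Reagents that add atoms: none
Why: Diimide reduction: HN=NH set free from NBSH delivers H2 by a concerted syn transfer whose rate falls steeply with alkene substitution, so the vinyl group should be saturated and the trisubstituted alkene kept; no bond at C3 is touched, and its label changes from R to S only because the new ethyl group ranks below the chain.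

Step 2
Reactants: 3 10-bromodecan-1-ol; 4 allylmagnesium bromide
Product: 7 tridec-12-en-1-ol, via bromomagnesium 10-bromodecan-1-olate 5 (not isolated), via bromomagnesium tridec-12-en-1-olate 6 (not isolated)
Conditions: 4 (3 equiv, Et2O solution), Li2CuCl4 (3 mol %), THF, −20 °C → rt; then 1 M HCl
Reagents that add atoms: none
Why: Kochi-type copper-catalysed coupling of a Grignard reagent with a primary alkyl bromide: the first equivalent of 4 only deprotonates the alcohol, the allylcopper species formed from further 4 displaces the unhindered primary bromide, and the magnesium alkoxide is a spectator, so no protecting group is needed.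

Step 3
Reactants: 8 2,3-dihydroxybenzoic acid
Product: 9 benzyl 2,3-bis(benzyloxy)benzoate
Conditions: BnBr (3.5 equiv), K2CO3 (4 equiv), DMF, 60 °C
Reagents that add atoms: benzyl bromide, BrCc1ccccc1
Why: Williamson-type O-alkylation: K2CO3 deprotonates the acid and both phenols (the hydrogen-bonded 2-OH last, hence the heating) and each oxygen anion displaces bromide from benzyl bromide by SN2, exhaustive benzylation being simpler than sparing the carboxyl group.

Step 4
Reactants: 9 benzyl 2,3-bis(benzyloxy)benzoate
Product: 11 2,3-bis(benzyloxy)benzoic acid, via potassium 2,3-bis(benzyloxy)benzoate 10 (not isolated)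
Conditions: KOH (aq, 3 equiv), MeOH/THF, reflux; then 2 M HCl
Reagents that add atoms: potassium hydroxide, [K+].[OH-]
Why: Saponification: hydroxide adds to the ester carbonyl and expels the benzyl alcoholate irreversibly to give carboxylate 10, the aryl benzyl ethers are inert to aqueous base, and acidification should precipitate 11.

Step 5
Reactants: 11 2,3-bis(benzyloxy)benzoic acid; 7 tridec-12-en-1-ol
Product: 12 tridec-12-en-1-yl 2,3-bis(benzyloxy)benzoate
Conditions: DCC (1.2 equiv), DMAP (0.2 equiv), CH2Cl2, 0 °C → rt
Reagents that add atoms: none
Why: Steglich esterification: DCC activates 11 as the O-acylisourea, DMAP relays the acyl group faster than the N-acylurea rearrangement, and the unhindered primary alcohol takes it up under neutral conditions that leave the terminal alkene and the benzyl ethers alone.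

Step 6
Reactants: 2 (S)-2,6-dimethyloct-2-ene; 12 tridec-12-en-1-yl 2,3-bis(benzyloxy)benzoate
Product: 14 (S)-16-methyloctadec-12-en-1-yl 2,3-bis(benzyloxy)benzoate (E/Z mixture), via (S)-4-methylhex-1-ene 13 (not isolated)
Conditions: 2 (4 equiv), second-generation Grubbs catalyst (H2IMes)(PCy3)Cl2Ru=CHPh (2 × 2.5 mol %), 1,4-benzoquinone (10 mol %), toluene, 40 °C, slow C2H4 stream until an aliquot shows no isopropylidene group; then Ar sparge, 40 °C; silica gel
Reagents that add atoms: none
Why: Olefin cross-metathesis through the Chauvin cycle: Ru=CH2 adds [2+2] to the trisubstituted alkene of 2 with the CMe2 carbon in the β-position of the ruthenacyclobutane, cycloreversion expels 2-methylpropene and leaves the alkylidene that carries C13, and this adds to the terminal alkene of 12 to form C12=C13 and return Ru=CH2, while alkylidene caught by ethene rests as 13 and re-enters in the same way. The closest known reaction type is the ruthenium-catalysed exchange between terminal alkenes and isopropylidene (prenyl-type) alkenes, familiar in the reverse sense as the capping of terminal alkenes with 2-methylpropene or 2-methylbut-2-ene and in this sense as ethenolysis and cross-metathesis of citronellyl-type terpenoids. No ring closes and no stereocentre is created; C16 lies three carbons from the reacting alkene and is carried through, and the E/Z mixture does not matter because step 7 saturates it. The step needs cross- over self-coupling and, above all, complete export of the =CMe2 groups: each can leave only together with a =CH2 unit, and since 12 alone would quickly lose its =CH2 units as ethene by self-metathesis, a mere excess of 2 would end by passing isopropylidene groups onto the ester chain. The ethene stream therefore supplies methylidene until no isopropylidene group is left, and the argon purge then lets the excess of C13–C18 alkylidene units pair with C12, the two self-coupled by-products carrying two ester groups or none and so being easy to remove from 14 on silica. 1,4-Benzoquinone quenches ruthenium hydrides, so the double bond should neither creep toward C16 nor give chain-shortened homologues by isomerisation–metathesis.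

Step 7
Reactants: 14 (S)-16-methyloctadec-12-en-1-yl 2,3-bis(benzyloxy)benzoate (E/Z mixture)
Product: 15 gentiside F, (S)-16-methyloctadecyl 2,3-dihydroxybenzoate
Conditions: H2 (3 bar), Pd/C (10 wt % Pd), EtOAc, rt, vigorous stirring
Reagents that add atoms: none
Why: Heterogeneous catalytic hydrogenation combined with hydrogenolysis: on palladium the unhindered 1,2-disubstituted alkene takes up H2 and both aryl benzyl ethers are cleaved at the benzylic C–O bond, the alkyl benzoate (no benzylic C–O bond) and the arene stay, and a good hydrogen supply keeps saturation faster than double-bond migration so that C16 should keep its configuration.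

Compound list
1 | (R)-3,7-dimethylocta-1,6-diene ((R)-β-citronellene) | C=C[C@H](C)CCC=C(C)C | starting material
2 | (S)-2,6-dimethyloct-2-ene | CC[C@H](C)CCC=C(C)C | intermediate
3 | 10-bromodecan-1-ol | OCCCCCCCCCCBr | starting material
4 | allylmagnesium bromide | C=CC[Mg]Br | starting material
5 | bromomagnesium 10-bromodecan-1-olate | BrCCCCCCCCCCO[Mg]Br | intermediate
6 | bromomagnesium tridec-12-en-1-olate | C=CCCCCCCCCCCCO[Mg]Br | intermediate
7 | tridec-12-en-1-ol | C=CCCCCCCCCCCCO | intermediate
8 | 2,3-dihydroxybenzoic acid | O=C(O)c1cccc(O)c1O | starting material
9 | benzyl 2,3-bis(benzyloxy)benzoate | O=C(OCc1ccccc1)c1cccc(OCc2ccccc2)c1OCc1ccccc1 | intermediate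
10 | potassium 2,3-bis(benzyloxy)benzoate | [K+].[O-]C(=O)c1cccc(OCc2ccccc2)c1OCc1ccccc1 | intermediate
11 | 2,3-bis(benzyloxy)benzoic acid | OC(=O)c1cccc(OCc2ccccc2)c1OCc1ccccc1 | intermediate
12 | tridec-12-en-1-yl 2,3-bis(benzyloxy)benzoate | C=CCCCCCCCCCCCOC(=O)c1cccc(OCc2ccccc2)c1OCc1ccccc1 | intermediate
13 | (S)-4-methylhex-1-ene | CC[C@H](C)CC=C | intermediate
14 | (S)-16-methyloctadec-12-en-1-yl 2,3-bis(benzyloxy)benzoate, E/Z mixture | CC[C@H](C)CCC=CCCCCCCCCCCCOC(=O)c1cccc(OCc2ccccc2)c1OCc1ccccc1 | intermediate
15 | gentiside F, (S)-16-methyloctadecyl 2,3-dihydroxybenzoate | CC[C@H](C)CCCCCCCCCCCCCCCOC(=O)c1cccc(O)c1O | target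

Total step count: 7. Longest linear sequence: 5 steps (8 → 9 → 11 → 12 → 14 → 15).

Steps most likely to fail

Step 6. The ruthenium methylidene may decay under ethene before all isopropylidene groups have been expelled, so that these groups are shuffled onto the ester chain instead of leaving. Self-coupling may also take too large a share in the argon phase.
- The fallback makes the same C12=C13 bond by olefination instead of metathesis. It sets out from 2 and comes back at 14.
- Ozonolysis of 2 (O3, CH2Cl2, −78 °C; Me2S) should give (S)-4-methylhexanal F1.
- Purchased 12-bromododecan-1-ol is heated with PPh3 in MeCN to give (12-hydroxydodecyl)triphenylphosphonium bromide F2.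
- Two equivalents of NaN(SiMe3)2 in THF convert F2 into sodium 12-(triphenylphosphoranylidene)dodecan-1-olate F3.
- A Wittig reaction of F3 with F1 (−78 °C → rt) should give (12Z,16S)-16-methyloctadec-12-en-1-ol F4.
- Steglich acylation of F4 with acid 11 (DCC, DMAP, CH2Cl2) delivers 14, mainly as the Z isomer, which step 7 treats alike.

Step 7. Palladium hydride may move the double bond along the chain ahead of saturation, which would erode the configuration at C16 if it reached C15. Ether cleavage may also stall through poisoning of the catalyst by ruthenium residues.
- The fallback separates the two tasks. It sets out from 14 and comes back at 15.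
- Metal-free saturation with diimide (NBSH, Et3N, CH2Cl2, rt), which cannot isomerise an alkene, should give (S)-16-methyloctadecyl 2,3-bis(benzyloxy)benzoate F5.
- The alkene-free F5 is then debenzylated (H2, Pd/C, EtOAc) to 15.

Step 1. Discrimination between the two alkenes may be incomplete, or the reduction may stall through disproportionation of diimide. Either is aggravated because a mixture of volatile hydrocarbons cannot be separated on silica.
- The fallback passes through a polar, purifiable intermediate. It sets out from 1 and comes back at 2.
- Hydroboration of the vinyl group with 9-BBN (THF, 0 °C → rt), which responds far more strongly to alkene substitution, gives 9-[(S)-3,7-dimethyloct-6-en-1-yl]-9-borabicyclo[3.3.1]nonane F6.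
- Oxidation (H2O2, NaOH) gives (R)-citronellol F7, which can be chromatographed.
- TsCl in pyridine gives (R)-citronellyl 4-methylbenzenesulfonate F8, and LiAlH4 in THF displaces the sulfonate by hydride to give 2.

Further compounds
F1 | step 6 | (S)-4-methylhexanal | CC[C@H](C)CCC=O
F2 | step 6 | (12-hydroxydodecyl)triphenylphosphonium bromide | [Br-].OCCCCCCCCCCCC[P+](c1ccccc1)(c1ccccc1)c1ccccc1
F3 | step 6 | sodium 12-(triphenylphosphoranylidene)dodecan-1-olate | [Na+].[O-]CCCCCCCCCCCC=P(c1ccccc1)(c1ccccc1)c1ccccc1
F4 | step 6 | (12Z,16S)-16-methyloctadec-12-en-1-ol | CC[C@H](C)CC/C=C\CCCCCCCCCCCO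
F5 | step 7 | (S)-16-methyloctadecyl 2,3-bis(benzyloxy)benzoate | CC[C@H](C)CCCCCCCCCCCCCCCOC(=O)c1cccc(OCc2ccccc2)c1OCc1ccccc1
F6 | step 1 | 9-[(S)-3,7-dimethyloct-6-en-1-yl]-9-borabicyclo[3.3.1]nonane | CC(C)=CCC[C@@H](C)CCB1C2CCCC1CCC2
F7 | step 1 | (R)-citronellol | OCC[C@H](C)CCC=C(C)C
F8 | step 1 | (R)-citronellyl 4-methylbenzenesulfonate | Cc1ccc(cc1)S(=O)(=O)OCC[C@H](C)CCC=C(C)C
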